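The ten-membered carbocycle (ring carbons a–j: lactone O–CH a, alkene b=c, acetoxy carbon d, epoxide e–f, methylenes g and h, angeloyloxy carbon i, lactone CH j) is cut at g–h. The oxygen on d, the e–f unsaturation behind the epoxide ring and the g–h bond are the 1,4-signature of a carbon nucleophile opening a vinyl epoxide. Zerovalent palladium therefore isomerises an open-chain trans d,e-epoxide, flanked by an isopropenyl group (f=g) and ending in a beta-keto sulfone (h, i), into the carbocycle. One operation creates the g–h bond, the Z alkene e=f and the free d-hydroxyl with its configuration intact. Lactone, methylene, esters and epoxide follow.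

Key step: step 11

Reading of the target:
- Descriptors are a S, d R, e R, f S, i R, j R.
- H-a and H-j are cis. The lactone is cis-fused, which corresponds to an anti aldol pair in the open chain.
- d and g are cis on the oxirane, so its alkene precursor must be Z.
- The oxirane oxygen is erythro to the oxygen on d (a ring-cis epoxy alcohol).
- The CIP letters at d and j change along the route with the substituents. No bond at these centres is ever broken after it is set.

Assumption: the 2-methylallyl ylide of (1R,4R,5R)-isothiocineole is taken to give the (R,R) trans epoxide; if the sense is opposite, the enantiomeric sulfide (from the other limonene) is used and nothing else changes.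

Assumption: the magnesium-catalysed aldol of the (S)-thiazolidinethione is taken to react on the enolate face left open in the non-chelated rotamer; the (R)-auxiliary is equally available.

Design choices:
- The keto sulfone is installed last. Its acidic CH2 would quench the sulfonium ylide.
- The epoxide is kept trans. A cis-divinyl epoxide would be open to Cope rearrangement.
- No protic acid is used after ring closure. The tert-butyl ester is removed with a silyl triflate, and the lactone is closed before any epoxide exists.
- Methylenation is run while only silyl ethers are present, with graded lability TES < TBS < TIPS.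
- The epoxide enters second to last, by delivery from the d-alkoxide. This is the mode that gives the erythro isomer. Undirected peripheral attack on the conformer with H-d inside would favour the other face.

Step 1
Reactants: 1 pyruvaldehyde dimethyl acetal; 2 diethyl {2-[methoxy(methyl)amino]-2-oxoethyl}phosphonate
Product: 3 (E)-N,4,4-trimethoxy-N,3-dimethylbut-2-enamide
Conditions: NaH, THF, 0 °C to rt; chromatography
Reagents that add atoms: none
Why: Horner–Wadsworth–Emmons olefination of an activated methyl ketone; the carbamoyl group should settle trans to the larger dimethoxymethyl group, which fixes the E alkene b=c, and any Z isomer is removed on silica.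

Step 2
Reactants: 3 (E)-N,4,4-trimethoxy-N,3-dimethylbut-2-enamide
Product: 4 (E)-4,4-dimethoxy-3-methylbut-2-enal
Conditions: iBu2AlH (1.1 equiv), THF, −78 °C; aq. potassium sodium tartrate
Reagents that add atoms: none
Why: Partial reduction of a Weinreb amide; the chelated aluminium hemiaminal persists until the neutral work-up, so the enal is released without over-reduction and the acetal is untouched.

Step 3
Reactants: 5 mono-tert-butyl succinate; 6 (S)-4-benzyl-1,3-thiazolidine-2-thione
Product: 7 tert-butyl 4-[(4S)-4-benzyl-2-thioxo-1,3-thiazolidin-3-yl]-4-oxobutanoate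
Conditions: EDC·HCl, DMAP (cat.), CH2Cl2, 0 °C to rt
Reagents that add atoms: none
Why: Carbodiimide (Steglich-type) N-acylation of the thiazolidinethione; only the free acid end of the half-ester can react.

Step 4
Reactants: 7 N-succinyl thiazolidinethione; 4 (E)-4,4-dimethoxy-3-methylbut-2-enal
Product: 9 tert-butyl (3S,4S,5E)-3-{[(4S)-4-benzyl-2-thioxo-1,3-thiazolidin-3-yl]carbonyl}-4-hydroxy-7,7-dimethoxy-6-methylhept-5-enoate, via trimethylsilyl ether 8 (not isolated)
Conditions: MgBr2·OEt2 (20 mol %), Et3N, Me3SiCl, EtOAc, rt; then PPTS, MeOH, 0 °C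
Reagents that add atoms: chlorotrimethylsilane C[Si](C)(C)Cl (silyl group kept only in 8)
Why: Magnesium-halide-catalysed direct anti-aldol of an N-acylthiazolidinethione with an enal lacking alpha-hydrogens, turned over by silylation of the aldolate; the benzyl group screens one face of the Z-enolate and sets j, the anti topology sets a, and methanolysis removes only the trimethylsilyl group because the acetal merely exchanges with methanol.

Step 5
Reactants: 9 anti-aldol adduct
Product: 10 tert-butyl (3S,4S,5E)-4-hydroxy-7,7-dimethoxy-3-[methoxy(methyl)carbamoyl]-6-methylhept-5-enoate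
Conditions: MeONHMe·HCl, imidazole, CH2Cl2, rt
Reagents that add atoms: N,O-dimethylhydroxylamine hydrochloride CNOC.Cl
Why: Aminolysis of the activated N-acylthiazolidinethione to the Weinreb amide; no metal amide is needed, the tert-butyl ester is inert, no stereocentre is touched and the auxiliary is recovered.

Step 6
Reactants: 10 hydroxy Weinreb amide
Product: 11 tert-butyl (3S,4S,5E)-7,7-dimethoxy-3-[methoxy(methyl)carbamoyl]-6-methyl-4-(triethylsilyloxy)hept-5-enoate
Conditions: Et3SiCl, imidazole, DMF, 0 °C to rt
Reagents that add atoms: chlorotriethylsilane CC[Si](Cl)(CC)CC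
Why: Silyl ether formation on the only free hydroxyl; the chloride is preferred to the triflate because a silyl triflate with a pyridine base would also attack the acetal.

Step 7
Reactants: 11 silyl ether acetal
Product: 12 tert-butyl (3S,4S,5E)-3-[methoxy(methyl)carbamoyl]-6-methyl-7-oxo-4-(triethylsilyloxy)hept-5-enoate
Conditions: 10% aq. oxalic acid on SiO2, CH2Cl2, rt
Reagents that add atoms: water O
Why: Acid-catalysed acetal hydrolysis; the conjugated acetal ionises through an allyl-stabilised oxocarbenium ion under conditions too mild for the secondary triethylsilyl ether or the tert-butyl ester, and the E geometry is kept.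

Step 8
Reactants: 13 (1R,4R,5R)-isothiocineole; 14 3-bromo-2-methylpropene
Product: 15 S-(2-methylallyl)isothiocineolium triflate
Conditions: LiOSO2CF3, CH2Cl2/H2O, rt
Reagents that add atoms: lithium triflate [Li+].[O-]S(=O)(=O)C(F)(F)F
Why: SN2 S-alkylation of the bicyclic sulfide on its exposed lone pair, made irreversible by exchange of bromide for non-nucleophilic triflate, should give one sulfonium diastereomer.

Step 9
Reactants: 15 sulfonium triflate; 12 enal
Product: 17 tert-butyl (3S,4S,5E)-3-[methoxy(methyl)carbamoyl]-6-[(2R,3R)-3-(prop-1-en-2-yl)oxiran-2-yl]-4-(triethylsilyloxy)hept-5-enoate, via sulfonium ylide 16 (not isolated)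
Conditions: 15 (1.3 equiv), LiN(SiMe3)2 (1.25 equiv), THF, −78 °C; then 12, −78 to −40 °C
Reagents that add atoms: none
Why: Asymmetric Johnson–Corey–Chaykovsky epoxidation with a chiral 2-substituted allyl sulfonium ylide; the rigid sulfide fixes ylide conformation and face, addition through the anti betaine and ring closure give the trans epoxide and set d (and e) under reagent control, and amide, ester and silyl ether ignore the ylide.

Step 10
Reactants: 18 methyl phenyl sulfone; 17 vinyl epoxide Weinreb amide
Product: 20 tert-butyl (3S,4S,5E)-6-[(2R,3R)-3-(prop-1-en-2-yl)oxiran-2-yl]-3-[(phenylsulfonyl)acetyl]-4-(triethylsilyloxy)hept-5-enoate, via lithiated sulfone 19 (not isolated)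
Conditions: 18 (2.2 equiv), n-BuLi (2.1 equiv), THF, −78 °C; then 17, −78 to −40 °C; AcOH quench
Reagents that add atoms: n-butyllithium [Li]CCCC (lithium kept only in 19)
Why: Acylation of a sulfonyl carbanion by a Weinreb amide; the chelated tetrahedral adduct stops the reaction at the ketone stage, and the hindered tert-butyl ester and the unactivated epoxide are not attacked at low temperature.

Step 11
Reactants: 20 open-chain keto sulfone vinyl epoxide
Product: 21 tert-butyl 2-[(1S,2S,3E,5S,6Z)-5-hydroxy-4,7-dimethyl-10-oxo-9-(phenylsulfonyl)-2-(triethylsilyloxy)cyclodeca-3,6-dien-1-yl]acetate (C1 = j, C2 = a, C5 = d, C9 = h; both h-epimers)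
Conditions: Pd(PPh3)4 (10 mol %), 1,2-bis(diphenylphosphino)ethane (10 mol %), THF, 45 °C, 20 added by syringe pump to 0.003 M
Reagents that add atoms: none
Why: This is a Tsuji–Trost allylic alkylation run as a neutral isomerisation, the closest known class being palladium-catalysed macrocyclisation of vinyl epoxides that carry a beta-keto sulfone: zerovalent palladium binds the 1,1-disubstituted alkene f=g, opens the strained e–O bond with inversion and leaves a pi-allyl cation over e–f–g beside the alkoxide on d. That alkoxide removes the acidic h proton, so the nucleophile exists only in a molecule that already holds the electrophile, which lets ring closure compete with oligomerisation under slow addition. Carbon h then attacks the CH2 terminus g on the face away from the metal in a 10-endo closure, the 8-exo alternative at e being disfavoured because e is secondary and stands next to the alkoxide carbon. The d–O bond is never broken, so d keeps the configuration set in step 9, and the only new stereocentre, h, is uncontrolled, labile and erased in step 12. Syn and anti allyl forms interconvert by pi–sigma–pi exchange, the methyl group on f brings their energies close, and the less strained transition state leading to a Z alkene inside an E,Z-cyclodecadiene should win. Ionisation at d through b=c is held back because that alkene is trisubstituted and screened by the silyloxy group on a, which is itself no leaving group for palladium.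

Step 12
Reactants: 21 macrocyclic keto sulfone
Product: 22 tert-butyl 2-[(1S,2S,3E,5S,6Z)-5-hydroxy-4,7-dimethyl-10-oxo-2-(triethylsilyloxy)cyclodeca-3,6-dien-1-yl]acetate
Conditions: SmI2 (3 equiv), THF/MeOH, −78 °C
Reagents that add atoms: none
Why: Reductive desulfonylation of a beta-keto sulfone by electron transfer; loss of sulfinate gives the samarium enolate on the h side, which methanol protonates, so j is not enolised and the silyloxy group on a is not eliminated.

Step 13
Reactants: 22 hydroxy ketone
Product: 23 tert-butyl 2-[(1S,2S,3E,5S,6Z)-4,7-dimethyl-10-oxo-2-(triethylsilyloxy)-5-(triisopropylsilyloxy)cyclodeca-3,6-dien-1-yl]acetate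
Conditions: iPr3SiOTf, 2,6-lutidine, CH2Cl2, −78 to 0 °C
Reagents that add atoms: triisopropylsilyl triflate CC(C)[Si](OS(=O)(=O)C(F)(F)F)(C(C)C)C(C)C
Why: Silyl ether formation with a silyl triflate and a hindered pyridine base, fast enough for the flanked bis-allylic alcohol and too mild to enolise the ketone; this is the most durable of the three graded silyl groups.

Step 14
Reactants: 23 ketone
Product: 24 tert-butyl 2-[(1R,2S,3E,5S,6Z,10R)-10-hydroxy-4,7-dimethyl-2-(triethylsilyloxy)-5-(triisopropylsilyloxy)cyclodeca-3,6-dien-1-yl]acetate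
Conditions: (S)-2-methyl-CBS-oxazaborolidine (1 equiv), catecholborane (3 equiv), toluene, −78 to −40 °C; MeOH quench
Reagents that add atoms: none
Why: Corey–Bakshi–Shibata reduction; the (S)-oxazaborolidine binds the ketone with the branched j side as large and the CH2 h side as small group and delivers hydride to the face that gives the R carbinol at i (1,3-syn to the oxygen on a), while catecholborane at low temperature leaves both ring alkenes alone.

Step 15
Reactants: 24 hydroxy tert-butyl ester
Product: 26 2-[(1R,2S,3E,5S,6Z,10R)-10-(tert-butyldimethylsilyloxy)-4,7-dimethyl-2-(triethylsilyloxy)-5-(triisopropylsilyloxy)cyclodeca-3,6-dien-1-yl]acetic acid, via silyl ester 25 (not isolated)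
Conditions: tBuMe2SiOTf (4 equiv), 2,6-lutidine (6 equiv), CH2Cl2, 0 °C to rt; then K2CO3, MeOH/THF/H2O, 0 °C; pH 5 buffer
Reagents that add atoms: tert-butyldimethylsilyl triflate CC(C)(C)[Si](C)(C)OS(=O)(=O)C(F)(F)F
Why: Silyl triflate and lutidine first silylate the i-hydroxyl and then, on warming, the ester carbonyl with loss of isobutene (non-protic tert-butyl ester cleavage), and carbonate hydrolyses only the silyl ester; this spares the bis-allylic ether and the strained diene the strong acid they would not tolerate.

Step 16
Reactants: 26 silyloxy acid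
Product: 28 cis-fused gamma-lactone on the E,Z-cyclodecadiene with d-OTIPS and i-OTBS (a S, d S, i R, j S), via hydroxy acid 27 (not isolated)
Conditions: HF·pyridine, pyridine, THF, 0 °C; then EDC·HCl, DMAP, CH2Cl2, rt
Reagents that add atoms: none
Why: Selective desilylation by graded silyl lability followed by carbodiimide lactonisation; only the a-hydroxyl is free, so the five-membered ring can close only to a, and the cis fusion follows from the anti a/j pair of step 4.

Step 17
Reactants: 28 lactone
Product: 31 alpha-methylene lactone with d-OTIPS and i-OTBS (a S, d S, i R, j S), via Mannich base 29 (not isolated), via trimethylammonium iodide 30 (not isolated)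
Conditions: LiN(iPr)2 (1.5 equiv), THF, −78 °C; CH2=NMe2+ I−, −78 °C to rt; MeI, MeOH, rt; sat. aq. NaHCO3/CH2Cl2
Reagents that add atoms: Eschenmoser's salt C=[N+](C)C.[I-]; iodomethane CI (methyl kept only in 30)
Why: Eschenmoser methylenation (lactone enolate Mannich reaction, quaternisation, Hofmann-type elimination); only silyl ethers accompany the lactone, so the strong base meets no other acidic or electrophilic group, and the enolate has no leaving group on j.

Step 18
Reactants: 31 bis-silyl ether
Product: 32 i-alcohol of the alpha-methylene lactone with d-OTIPS (a S, d S, i R, j R)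
Conditions: HF·pyridine, pyridine, THF, 0 °C to rt, monitored
Reagents that add atoms: none
Why: Selective fluoride-acid desilylation; the tert-butyldimethylsilyl ether is cleaved well before the triisopropylsilyl ether, and the medium is too weakly acidic to ionise the bis-allylic C–O bond.

Step 19
Reactants: 33 angelic acid; 32 i-alcohol
Product: 35 i-angelate with d-OTIPS (a S, d S, i R, j R), via mixed anhydride 34 (not isolated)
Conditions: 33, 2,4,6-trichlorobenzoyl chloride, Et3N, toluene, rt; then 32, 80 °C
Reagents that add atoms: 2,4,6-trichlorobenzoyl chloride O=C(Cl)c1c(Cl)cc(Cl)cc1Cl (aroyl group kept only in 34)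
Why: Yamaguchi-type mixed-anhydride esterification run without a nucleophilic pyridine catalyst, the established way to acylate hindered alcohols with angelic acid without Z-to-E isomerisation; configuration at i is retained.

Step 20
Reactants: 35 silyl ether
Product: 36 d-alcohol: bis-allylic alcohol with i-angelate and alpha-methylene lactone (a S, d S, i R, j R)
Conditions: Bu4NF, AcOH (1:1), THF, 0 °C to rt
Reagents that add atoms: none
Why: Fluoride desilylation buffered with acetic acid, so that neither the Michael acceptor nor the esters meet a basic medium.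

Step 21
Reactants: 36 bis-allylic alcohol
Product: 37 epoxy alcohol (a S, d R, e R, f S, i R, j R)
Conditions: Ti(OiPr)4 (1.2 equiv), D-(−)-diisopropyl tartrate (1.5 equiv), tBuOOH (2 equiv), 4 Å MS, CH2Cl2, −20 °C
Reagents that add atoms: tert-butyl hydroperoxide CC(C)(C)OO
Why: Sharpless asymmetric epoxidation used in its kinetic-resolution sense; with the D-(−)-tartrate the d-alkoxide is matched for oxygen delivery to e=f on the face giving the erythro, ring-cis epoxy alcohol (e R, f S), the same carbinol is mismatched for b=c, which is also deactivated by the allylic lactone oxygen, and the two conjugated ester alkenes are inert to the titanium peroxide.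

Step 22
Reactants: 37 epoxy alcohol
Product: 38 target CNP0519641.1
Conditions: Ac2O, pyridine, DMAP (cat.), CH2Cl2, 0 °C
Reagents that add atoms: acetic anhydride CC(=O)OC(C)=O
Why: Acetylation of the only free hydroxyl under weakly basic conditions that cause neither Payne rearrangement nor angelate isomerisation; configuration at d is retained.

Compound list
1 | pyruvaldehyde dimethyl acetal | CC(=O)C(OC)OC | starting material
2 | diethyl {2-[methoxy(methyl)amino]-2-oxoethyl}phosphonate | CCOP(=O)(CC(=O)N(C)OC)OCC | starting material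
3 | (E)-N,4,4-trimethoxy-N,3-dimethylbut-2-enamide | CON(C)C(=O)/C=C(\C)C(OC)OC | intermediate
4 | (E)-4,4-dimethoxy-3-methylbut-2-enal | O=C/C=C(\C)C(OC)OC | intermediate
5 | mono-tert-butyl succinate | CC(C)(C)OC(=O)CCC(=O)O | starting material
6 | (S)-4-benzyl-1,3-thiazolidine-2-thione | S=C1N[C@@H](Cc2ccccc2)CS1 | starting material
7 | tert-butyl 4-[(4S)-4-benzyl-2-thioxo-1,3-thiazolidin-3-yl]-4-oxobutanoate | CC(C)(C)OC(=O)CCC(=O)N1[C@@H](Cc2ccccc2)CSC1=S | intermediate
8 | 4-O-trimethylsilyl ether of 9 | S=C1SC[C@H](Cc2ccccc2)N1C(=O)[C@@H](CC(=O)OC(C)(C)C)[C@@H](O[Si](C)(C)C)/C=C(\C)C(OC)OC | intermediate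
9 | anti-aldol adduct (3S,4S,5E; auxiliary 4S) | S=C1SC[C@H](Cc2ccccc2)N1C(=O)[C@@H](CC(=O)OC(C)(C)C)[C@@H](O)/C=C(\C)C(OC)OC | intermediate
10 | hydroxy Weinreb amide (3S,4S,5E) | CON(C)C(=O)[C@@H](CC(=O)OC(C)(C)C)[C@@H](O)/C=C(\C)C(OC)OC | intermediate
11 | triethylsilyl ether of 10 | CON(C)C(=O)[C@@H](CC(=O)OC(C)(C)C)[C@@H](O[Si](CC)(CC)CC)/C=C(\C)C(OC)OC | intermediate
12 | enal Weinreb amide (3S,4S,5E) | CON(C)C(=O)[C@@H](CC(=O)OC(C)(C)C)[C@@H](O[Si](CC)(CC)CC)/C=C(\C)C=O | intermediate
13 | (1R,4R,5R)-isothiocineole (4,7,7-trimethyl-6-thiabicyclo[3.2.1]octane) | C[C@@H]1CC[C@@H]2C[C@H]1SC2(C)C | starting material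
14 | 3-bromo-2-methylpropene | C=C(C)CBr | starting material
15 | S-(2-methylallyl)isothiocineolium triflate (allyl group on the exo lone pair) | C[C@@H]1CC[C@@H]2C[C@H]1[S@@+](CC(C)=C)C2(C)C.[O-]S(=O)(=O)C(F)(F)F | intermediate
16 | 2-methylallylide of 15 | C[C@@H]1CC[C@@H]2C[C@H]1[S@@+]([CH-]C(C)=C)C2(C)C | intermediate
17 | trans isopropenyl epoxide Weinreb amide (a S, j S, d R, e R) | CON(C)C(=O)[C@@H](CC(=O)OC(C)(C)C)[C@@H](O[Si](CC)(CC)CC)/C=C(\C)[C@H]1O[C@@H]1C(C)=C | intermediate
18 | methyl phenyl sulfone | CS(=O)(=O)c1ccccc1 | starting material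
19 | (phenylsulfonyl)methyllithium | [Li]CS(=O)(=O)c1ccccc1 | intermediate
20 | open-chain beta-keto sulfone with trans isopropenyl epoxide (a S, j S, d R, e R) | O=S(=O)(c1ccccc1)CC(=O)[C@@H](CC(=O)OC(C)(C)C)[C@@H](O[Si](CC)(CC)CC)/C=C(\C)[C@H]1O[C@@H]1C(C)=C | intermediate
21 | ten-membered keto sulfone with Z-allylic alcohol (a S, d S, j S; h-epimers) | CC[Si](CC)(CC)O[C@H]1/C=C(\C)[C@@H](O)/C=C(/C)CC(S(=O)(=O)c2ccccc2)C(=O)[C@H]1CC(=O)OC(C)(C)C | intermediate
22 | desulfonylated hydroxy ketone (a S, d S, j S) | CC[Si](CC)(CC)O[C@H]1/C=C(\C)[C@@H](O)/C=C(/C)CCC(=O)[C@H]1CC(=O)OC(C)(C)C | intermediate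
23 | d-O-triisopropylsilyl ketone (a S, d S, j S) | CC[Si](CC)(CC)O[C@H]1/C=C(\C)[C@@H](O[Si](C(C)C)(C(C)C)C(C)C)/C=C(/C)CCC(=O)[C@H]1CC(=O)OC(C)(C)C | intermediate
24 | i-alcohol (a S, d S, i R, j R) | CC[Si](CC)(CC)O[C@H]1/C=C(\C)[C@@H](O[Si](C(C)C)(C(C)C)C(C)C)/C=C(/C)CC[C@@H](O)[C@H]1CC(=O)OC(C)(C)C | intermediate
25 | i-O-TBS ether, TBS ester | CC[Si](CC)(CC)O[C@H]1/C=C(\C)[C@@H](O[Si](C(C)C)(C(C)C)C(C)C)/C=C(/C)CC[C@@H](O[Si](C)(C)C(C)(C)C)[C@H]1CC(=O)O[Si](C)(C)C(C)(C)C | intermediate
26 | tris-silyloxy carboxylic acid (a S, d S, i R, j R) | CC[Si](CC)(CC)O[C@H]1/C=C(\C)[C@@H](O[Si](C(C)C)(C(C)C)C(C)C)/C=C(/C)CC[C@@H](O[Si](C)(C)C(C)(C)C)[C@H]1CC(=O)O | intermediate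
27 | a-hydroxy acid (a S, d S, i R, j S) | O[C@H]1/C=C(\C)[C@@H](O[Si](C(C)C)(C(C)C)C(C)C)/C=C(/C)CC[C@@H](O[Si](C)(C)C(C)(C)C)[C@H]1CC(=O)O | intermediate
28 | cis-fused gamma-lactone, d-OTIPS, i-OTBS | C1C(=O)O[C@H]2/C=C(\C)[C@@H](O[Si](C(C)C)(C(C)C)C(C)C)/C=C(/C)CC[C@@H](O[Si](C)(C)C(C)(C)C)[C@@H]12 | intermediate
29 | alpha-(dimethylaminomethyl) lactone (alpha-carbon epimers) | CN(C)CC1C(=O)O[C@H]2/C=C(\C)[C@@H](O[Si](C(C)C)(C(C)C)C(C)C)/C=C(/C)CC[C@@H](O[Si](C)(C)C(C)(C)C)[C@@H]12 | intermediate
30 | trimethylammonium iodide of 29 | C[N+](C)(C)CC1C(=O)O[C@H]2/C=C(\C)[C@@H](O[Si](C(C)C)(C(C)C)C(C)C)/C=C(/C)CC[C@@H](O[Si](C)(C)C(C)(C)C)[C@@H]12.[I-] | intermediate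
31 | alpha-methylene lactone, d-OTIPS, i-OTBS | C=C1C(=O)O[C@H]2/C=C(\C)[C@@H](O[Si](C(C)C)(C(C)C)C(C)C)/C=C(/C)CC[C@@H](O[Si](C)(C)C(C)(C)C)[C@@H]12 | intermediate
32 | alpha-methylene lactone, d-OTIPS, i-OH | C=C1C(=O)O[C@H]2/C=C(\C)[C@@H](O[Si](C(C)C)(C(C)C)C(C)C)/C=C(/C)CC[C@@H](O)[C@@H]12 | intermediate
33 | angelic acid ((Z)-2-methylbut-2-enoic acid) | C/C=C(/C)C(=O)O | starting material
34 | angelic 2,4,6-trichlorobenzoic anhydride | C/C=C(/C)C(=O)OC(=O)c1c(Cl)cc(Cl)cc1Cl | intermediate
35 | i-angelate, d-OTIPS | C=C1C(=O)O[C@H]2/C=C(\C)[C@@H](O[Si](C(C)C)(C(C)C)C(C)C)/C=C(/C)CC[C@@H](OC(=O)/C(C)=C\C)[C@@H]12 | intermediate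
36 | i-angelate, d-OH (bis-allylic alcohol) | C=C1C(=O)O[C@H]2/C=C(\C)[C@@H](O)/C=C(/C)CC[C@@H](OC(=O)/C(C)=C\C)[C@@H]12 | intermediate
37 | e,f-epoxy d-alcohol | C=C1C(=O)O[C@H]2/C=C(\C)[C@@H](O)[C@H]3O[C@@]3(C)CC[C@@H](OC(=O)/C(C)=C\C)[C@@H]12 | intermediate
38 | CNP0519641.1 | C=C1C(=O)O[C@H]2/C=C(\C)[C@@H](OC(C)=O)[C@H]3O[C@@]3(C)CC[C@@H](OC(=O)/C(C)=C\C)[C@@H]12 | target

Total step count: 22. Longest linear sequence: 20 steps (1, 2, 4–7, 9–22).

Steps most likely to fail

Step 11.
- What may go wrong: oligomerisation may outrun ring closure. Closure may run through the syn allyl form to an E alkene, or at e to the eight-membered ring. The vinyl epoxide may isomerise by hydride shift before carbon attack.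
- The fallback closes the ring at e=f instead of g–h. It sets out from 12 and comes back at 23.
- Vinylmagnesium bromide at −78 °C adds to the aldehyde of 12 faster than to the Weinreb amide. It gives the d-configured vinyl carbinol F1 beside its d-epimer F2, which is removed by chromatography.
- iPr3SiOTf and 2,6-lutidine give the triisopropylsilyl ether F3.
- 3-Methylbut-3-enylmagnesium bromide converts the Weinreb amide into the dienyl ketone F4.
- Ring-closing metathesis with the second-generation Hoveyda–Grubbs catalyst in hot dilute toluene joins e and f with loss of ethene. A ten-membered ring is expected to accept the trisubstituted alkene only as Z, which delivers 23.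

Step 21.
- What may go wrong: oxygen transfer to the Z-trisubstituted alkene may be sluggish, or discrimination between the two alkenes allylic to d may be poor.
- The fallback gives up hydroxyl direction and swaps the last two operations. It sets out from 36 and comes back at 38.
- Ac2O and pyridine give the diene acetate F5.
- F5 is submitted to Shi epoxidation: D-fructose-derived ketone, KHSO5 as 2KHSO5·KHSO4·K2SO4, K2CO3 buffer, MeCN/dimethoxymethane/water, 0 °C.
- The spiro transition state of this ketone enantiomer places oxygen on the face that gives e R and f S. Meanwhile b=c is deactivated by two allylic acyloxy groups.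

Step 14.
- What may go wrong: facial selectivity may be poor because the ring conformation overrides the catalyst.
- The fallback accepts the ring's own bias and corrects it afterwards. It sets out from 23 and comes back at 24.
- Reduction with LiBH(s-Bu)3 in THF at −78 °C from the open ring face gives the i-epimeric alcohol F6.
- Mitsunobu inversion (4-nitrobenzoic acid, PPh3, diisopropyl azodicarboxylate, toluene) gives the inverted 4-nitrobenzoate F7.
- K2CO3 in MeOH at 0 °C releases 24.

Further compounds
F1 | step 11 | d-configured vinyl carbinol Weinreb amide (a S, j S, d S) | CON(C)C(=O)[C@@H](CC(=O)OC(C)(C)C)[C@@H](O[Si](CC)(CC)CC)/C=C(\C)[C@@H](O)C=C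
F2 | step 11 | d-epimer of F1 | CON(C)C(=O)[C@@H](CC(=O)OC(C)(C)C)[C@@H](O[Si](CC)(CC)CC)/C=C(\C)[C@H](O)C=C
F3 | step 11 | triisopropylsilyl ether of F1 | CON(C)C(=O)[C@@H](CC(=O)OC(C)(C)C)[C@@H](O[Si](CC)(CC)CC)/C=C(\C)[C@@H](O[Si](C(C)C)(C(C)C)C(C)C)C=C
F4 | step 11 | dienyl ketone for ring-closing metathesis | C=C(C)CCC(=O)[C@@H](CC(=O)OC(C)(C)C)[C@@H](O[Si](CC)(CC)CC)/C=C(\C)[C@@H](O[Si](C(C)C)(C(C)C)C(C)C)C=C
F5 | step 21 | diene acetate (target lacking the epoxide oxygen) | C=C1C(=O)O[C@H]2/C=C(\C)[C@@H](OC(C)=O)/C=C(/C)CC[C@@H](OC(=O)/C(C)=C\C)[C@@H]12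
F6 | step 14 | i-epimer of 24 | CC[Si](CC)(CC)O[C@H]1/C=C(\C)[C@@H](O[Si](C(C)C)(C(C)C)C(C)C)/C=C(/C)CC[C@H](O)[C@H]1CC(=O)OC(C)(C)C
F7 | step 14 | 4-nitrobenzoate of 24 | CC[Si](CC)(CC)O[C@H]1/C=C(\C)[C@@H](O[Si](C(C)C)(C(C)C)C(C)C)/C=C(/C)CC[C@@H](OC(=O)c2ccc(cc2)[N+](=O)[O-])[C@H]1CC(=O)OC(C)(C)C
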